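## Retrosynthetic overview

1. The target comes from a 4′,4′,5′-trisubstituted cyclopent-2-enone: the C-4′ bromide by reversible conjugate addition of HBr, the C-2′ carbinol by ketone reduction.
2. The cyclopentanone ring and its C-1′ quaternary centre come from a semipinacol ring expansion of a 1-alkenylcyclobutanol (cyclobutane to cyclopentane); the 4,4a-trans-diol comes from the C-4=C-4a alkene by epoxidation and hydrolysis.
3. The alkenylcyclobutanol comes from a C-6 bromodecalone plus the dianion of 1-(1-bromoethenyl)-2,2-dimethylcyclobutanol (2,2-dimethylcyclobutanone + bromoethene).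
4. The bromodecalone comes from (R)-Wieland–Miescher ketone: C-1 carbonyl to vinyl bromide to equatorial bromide, C-4 methyl by γ-methylenation and 1,6-reduction.
5. Ring order: ring A is the starting cyclohexanedione, ring B is closed by the Robinson annulation, and the cyclobutane is brought in intact and enlarged to the cyclopentane last.

Assumption: 2,2-dimethylcyclobutan-1-one and bromoethene are taken as commercial. Positions follow the target (decalin C-1 CHBr, C-4 C(OH)Me, C-4a C–OH, C-6 carbinol, C-8a C–Me; cyclopentane C-1′ quaternary, C-2′ CHOH, C-4′ CHBr, C-5′ CMe2), and α is the face opposite the C-8a methyl.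

## Route

Step 1
Reactants: 1 cyclohexane-1,3-dione
Product: 2 2-methylcyclohexane-1,3-dione
Conditions: MeI, KOH, H2O/dioxane, reflux
Reagents that add atoms: iodomethane, CI
Why: C-methylation of the doubly stabilised enolate at C-2 (β-diketone C-alkylation); no stereocentre is formed.

Step 2
Reactants: 2 2-methylcyclohexane-1,3-dione; 3 but-3-en-2-one
Product: 5 (R)-Wieland–Miescher ketone, via triketone 4 (not isolated)
Conditions: 3, Et3N (cat.), neat, rt; then D-proline (5 mol %), DMSO, rt; recrystallise
Reagents that add atoms: none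
Why: Michael addition followed by the proline-enamine aldol condensation (Hajos–Parrish–Eder–Sauer–Wiechert Robinson annulation), in which D-proline selects one of the two enantiotopic ring carbonyls and so sets the C-8a quaternary centre as R (the L-catalyst is known to give S).

Step 3
Reactants: 5 (R)-Wieland–Miescher ketone
Product: 7 (4aR)-5-bromo-4a-methyl-4,4a,7,8-tetrahydronaphthalen-2(3H)-one, via silyl hydrazone 6 (not isolated)
Conditions: TBSNHNHTBS, Sc(OTf)3 (cat.), CH2Cl2, 0 °C to rt; then Br2 (2 equiv), 2-tert-butyl-1,1,3,3-tetramethylguanidine, CH2Cl2, 0 °C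
Reagents that add atoms: bromine, BrBr
Why: The saturated C-1 carbonyl condenses faster than the vinylogous C-6 carbonyl (the same preference as in C-1 ketalisation of this diketone), and oxidation of the N-silyl hydrazone with bromine and base gives the C-1 vinyl bromide (Barton vinyl halide synthesis, N-silylhydrazone variant).

Step 4
Reactants: 7 (4aR)-5-bromo-4a-methyl-4,4a,7,8-tetrahydronaphthalen-2(3H)-one
Product: 8 (4aR)-5-bromo-4a-methyl-8-methylidene-4,4a,7,8-tetrahydronaphthalen-2(3H)-one
Conditions: CH2(OEt)2, POCl3, NaOAc, CHCl3, reflux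
Reagents that add atoms: diethoxymethane, CCOCOCC
Why: The dienol ether formed in the flask is attacked at its γ-carbon (C-4) by the ethoxymethyl cation and then loses ethanol, the one-step γ-methylenation known for 6-methylene steroid enones (vinylogous Mannich-type alkylation and elimination).

Step 5
Reactants: 8 (4aR)-5-bromo-4a-methyl-8-methylidene-4,4a,7,8-tetrahydronaphthalen-2(3H)-one
Product: 9 (4aR)-5-bromo-4a,8-dimethyl-3,4,4a,7-tetrahydronaphthalen-2(1H)-one
Conditions: LiBH(s-Bu)3, THF, −78 °C; then AcOH, −78 °C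
Reagents that add atoms: none
Why: The bulky hydride adds 1,6 to the unhindered exocyclic methylene, and kinetic protonation of the linear dienolate at C-5 gives the deconjugated ketone with the tetrasubstituted C-4=C-4a alkene (conjugate reduction with kinetic deconjugation).

Step 6
Reactants: 9 (4aR)-5-bromo-4a,8-dimethyl-3,4,4a,7-tetrahydronaphthalen-2(1H)-one
Product: 10 (4aR,5R)-5-bromo-4a,8-dimethyl-3,4,4a,5,6,7-hexahydronaphthalen-2(1H)-one
Conditions: Mn(dpm)3 (10 mol %), PhSiH3, t-BuOOH, i-PrOH, rt
Reagents that add atoms: none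
Why: Metal-hydride hydrogen-atom-transfer hydrogenation of the vinyl bromide with retention of the C–Br bond: H adds to C-2, and the α-bromo radical at C-1 takes its hydrogen axially from the open α face, so bromine ends equatorial and cis to the C-8a methyl (also the more stable epimer), while the tetrasubstituted alkene is inert.

Step 7
Reactants: 11 2,2-dimethylcyclobutan-1-one; 12 bromoethene
Product: 14 1-(1-bromoethenyl)-2,2-dimethylcyclobutan-1-ol, via (1-bromoethenyl)lithium 13 (not isolated)
Conditions: 12, LiN(i-Pr)2, THF/Et2O/pentane (4:1:1), −110 °C; then 11, −110 to −78 °C; aq. NH4Cl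
Reagents that add atoms: none
Why: α-Deprotonation of bromoethene at −110 °C gives the 1-bromovinyl carbenoid, which adds 1,2 to the strained, electrophilic cyclobutanone (carbonyl addition); the carbinol is racemic and this centre is erased in step 9.

Step 8
Reactants: 14 1-(1-bromoethenyl)-2,2-dimethylcyclobutan-1-ol; 10 (4aR,5R)-5-bromo-4a,8-dimethyl-3,4,4a,5,6,7-hexahydronaphthalen-2(1H)-one
Product: 17 (2S,4aR,5R)-5-bromo-2-[1-(1-hydroxy-2,2-dimethylcyclobutyl)ethenyl]-4a,8-dimethyl-1,2,3,4,4a,5,6,7-octahydronaphthalen-2-ol, via dilithio alkoxide 15 (not isolated), via organocerium reagent 16 (not isolated)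
Conditions: 14 (1.5 equiv), t-BuLi (3 equiv per 14), Et2O, −78 °C; CeCl3, THF, −78 °C; then 10, −78 °C; aq. NH4Cl
Reagents that add atoms: none
Why: Bromine–lithium exchange and transmetalation give a weakly basic organocerium that adds to the readily enolised β,γ-unsaturated ketone (Imamoto organocerium carbonyl addition), and this bulky α-branched alkenyl nucleophile enters equatorially, so the C-6 hydroxyl is axial (α); the cyclobutanol carbon is a 1:1 epimer mixture carried on as such.

Step 9
Reactants: 17 (2S,4aR,5R)-5-bromo-2-[1-(1-hydroxy-2,2-dimethylcyclobutyl)ethenyl]-4a,8-dimethyl-1,2,3,4,4a,5,6,7-octahydronaphthalen-2-ol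
Product: 18 (2R)-2-[(2S,4aR,5R)-5-bromo-2-hydroxy-4a,8-dimethyl-1,2,3,4,4a,5,6,7-octahydronaphthalen-2-yl]-2,3,3-trimethylcyclopentan-1-one
Conditions: trans-N,N′-bis(3,5-di-tert-butylsalicylidene)-1,2-cyclohexanediaminocobalt (divalent cobalt, 5 mol %) of the appropriate hand, N-fluoro-2,4,6-trimethylpyridinium triflate (1.5 equiv), PhSiH3 (1.2 equiv), PhCF3, 0 °C
Reagents that add atoms: none
Why: Proposed new method: a cobalt hydride transfers a hydrogen atom to the CH2 terminus of the 1,1-disubstituted alkene, the tertiary radical at the future C-1′ is captured by cobalt and oxidised by the N-fluoropyridinium salt to a tetravalent alkylcobalt (a masked tertiary cation), and the electron-rich CMe2 ring bond of the cyclobutanol, antiperiplanar to C–Co, migrates with loss of cobalt and of the carbinol proton (about 20 kcal/mol of strain released), forming the cyclopentanone and the C-1′ quaternary centre; the face is set by the chiral salen ligand that holds the C–Co bond (antipode chosen as the matched one after testing both), so both carbinol epimers should converge on one ketone, and the acid-labile tertiary allylic C-6 carbinol never meets a Brønsted acid; the closest known reactions are cobalt-salen/N-fluoropyridinium/silane radical–polar crossover hydrofunctionalisations of alkenes and the halonium- or acid-induced semipinacol ring expansion of 1-alkenylcyclobutanols.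

Step 10
Reactants: 18 (2R)-2-[(2S,4aR,5R)-5-bromo-2-hydroxy-4a,8-dimethyl-1,2,3,4,4a,5,6,7-octahydronaphthalen-2-yl]-2,3,3-trimethylcyclopentan-1-one
Product: 20 (2R)-2-[(2S,4aR,5R,8S,8aS)-5-bromo-2,8,8a-trihydroxy-4a,8-dimethyldecahydronaphthalen-2-yl]-2,3,3-trimethylcyclopentan-1-one, via α-epoxide 19 (not isolated)
Conditions: mCPBA (1.05 equiv), CH2Cl2, −20 °C; then THF/H2O, HClO4 (cat.), 0 °C to rt
Reagents that add atoms: 3-chloroperoxybenzoic acid, OOC(=O)c1cccc(Cl)c1; water, O
Why: The peracid attacks the only alkene from the α face, opposite the C-8a methyl and guided by hydrogen bonding to the axial C-6 hydroxyl (Henbest-type directed epoxidation), and acid hydrolysis opens the epoxide trans-diaxially (Fürst–Plattner) by water attack at C-4 from the β face, giving the 4β,4aα-diol.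

Step 11
Reactants: 20 (2R)-2-[(2S,4aR,5R,8S,8aS)-5-bromo-2,8,8a-trihydroxy-4a,8-dimethyldecahydronaphthalen-2-yl]-2,3,3-trimethylcyclopentan-1-one
Product: 21 (5R)-5-[(2S,4aR,5R,8S,8aS)-5-bromo-2,8,8a-trihydroxy-4a,8-dimethyldecahydronaphthalen-2-yl]-4,4,5-trimethylcyclopent-2-en-1-one
Conditions: 2-iodoxybenzoic acid, 4-methoxypyridine N-oxide, DMSO, rt to 45 °C
Reagents that add atoms: none
Why: Hypervalent-iodine dehydrogenation of the ketone through its only enolisable side (C-3′) gives the enone; the three tertiary alcohols cannot be oxidised and the trans-diaxial diol cannot form the cyclic ester needed for cleavage.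

Step 12
Reactants: 21 (5R)-5-[(2S,4aR,5R,8S,8aS)-5-bromo-2,8,8a-trihydroxy-4a,8-dimethyldecahydronaphthalen-2-yl]-4,4,5-trimethylcyclopent-2-en-1-one
Product: 23 (1R,4S,4aS,6S,8aR)-1-bromo-6-[(1S,2R,4S)-4-bromo-2-hydroxy-1,5,5-trimethylcyclopentyl]-4,8a-dimethyldecahydronaphthalene-4,4a,6-triol, via bromo ketone 22 (not isolated)
Conditions: HBr (33% in AcOH, 3 equiv), CH2Cl2, −20 to 0 °C until the C-4′ epimers have equilibrated; evaporate cold; then NaBH4, MeOH, −40 °C
Reagents that add atoms: hydrogen bromide, Br
Why: Conjugate addition of HBr is reversible, so C-4′ settles in the more stable arrangement with bromine pseudo-equatorial and cis to the pseudo-equatorial decalinyl group, and borohydride then attacks the ketone from the face opposite the decalinyl group and the bromine, placing the C-2′ hydroxyl cis to both (1,2-reduction under steric control).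

## Compound list

1 | cyclohexane-1,3-dione | O=C1CCCC(=O)C1 | starting material
2 | 2-methylcyclohexane-1,3-dione | CC1C(=O)CCCC1=O | intermediate
3 | but-3-en-2-one | CC(=O)C=C | starting material
4 | 2-methyl-2-(3-oxobutyl)cyclohexane-1,3-dione | CC(=O)CCC1(C)C(=O)CCCC1=O | intermediate
5 | (8aR)-8a-methyl-3,4,8,8a-tetrahydronaphthalene-1,6(2H,7H)-dione, (R)-Wieland–Miescher ketone | O=C1CC[C@@]2(C)C(=O)CCCC2=C1 | intermediate
6 | C-1 N-(tert-butyldimethylsilyl)hydrazone of 5 | O=C1CC[C@@]2(C)C(=NN[Si](C)(C)C(C)(C)C)CCCC2=C1 | intermediate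
7 | (4aR)-5-bromo-4a-methyl-4,4a,7,8-tetrahydronaphthalen-2(3H)-one | O=C1CC[C@@]2(C)C(Br)=CCCC2=C1 | intermediate
8 | (4aR)-5-bromo-4a-methyl-8-methylidene-4,4a,7,8-tetrahydronaphthalen-2(3H)-one | O=C1CC[C@@]2(C)C(Br)=CCC(=C)C2=C1 | intermediate
9 | (4aR)-5-bromo-4a,8-dimethyl-3,4,4a,7-tetrahydronaphthalen-2(1H)-one | O=C1CC[C@@]2(C)C(Br)=CCC(C)=C2C1 | intermediate
10 | (4aR,5R)-5-bromo-4a,8-dimethyl-3,4,4a,5,6,7-hexahydronaphthalen-2(1H)-one (Br equatorial, cis to the angular methyl) | O=C1CC[C@@]2(C)[C@H](Br)CCC(C)=C2C1 | intermediate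
11 | 2,2-dimethylcyclobutan-1-one | CC1(C)CCC1=O | starting material
12 | bromoethene | C=CBr | starting material
13 | (1-bromoethenyl)lithium | [Li]C(Br)=C | intermediate
14 | 1-(1-bromoethenyl)-2,2-dimethylcyclobutan-1-ol (racemic) | OC1(C(Br)=C)CCC1(C)C | intermediate
15 | lithium 1-(1-lithioethenyl)-2,2-dimethylcyclobutan-1-olate | [Li]OC1(C([Li])=C)CCC1(C)C | intermediate
16 | dichlorocerium reagent from 15 (alkenyl–CeCl2, lithium alkoxide) | [Li]OC1(C(=C)[Ce](Cl)Cl)CCC1(C)C | intermediate
17 | (2S,4aR,5R)-5-bromo-2-[1-(1-hydroxy-2,2-dimethylcyclobutyl)ethenyl]-4a,8-dimethyl-1,2,3,4,4a,5,6,7-octahydronaphthalen-2-ol (1:1 epimers at the cyclobutanol carbon) | C=C(C1(O)CCC1(C)C)[C@]1(O)CC[C@@]2(C)[C@H](Br)CCC(C)=C2C1 | intermediate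
18 | (2R)-2-[(2S,4aR,5R)-5-bromo-2-hydroxy-4a,8-dimethyl-1,2,3,4,4a,5,6,7-octahydronaphthalen-2-yl]-2,3,3-trimethylcyclopentan-1-one | CC1(C)CCC(=O)[C@@]1(C)[C@]1(O)CC[C@@]2(C)[C@H](Br)CCC(C)=C2C1 | intermediate
19 | C-4/C-4a α-epoxide of 18 (oxirane oxygen on the face of the C-6 hydroxyl, opposite the angular methyl) | CC1(C)CCC(=O)[C@@]1(C)[C@]1(O)CC[C@@]2(C)[C@H](Br)CC[C@@]3(C)O[C@@]23C1 | intermediate
20 | (2R)-2-[(2S,4aR,5R,8S,8aS)-5-bromo-2,8,8a-trihydroxy-4a,8-dimethyldecahydronaphthalen-2-yl]-2,3,3-trimethylcyclopentan-1-one | CC1(C)CCC(=O)[C@@]1(C)[C@]1(O)CC[C@@]2(C)[C@H](Br)CC[C@](C)(O)[C@]2(O)C1 | intermediate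
21 | (5R)-5-[(2S,4aR,5R,8S,8aS)-5-bromo-2,8,8a-trihydroxy-4a,8-dimethyldecahydronaphthalen-2-yl]-4,4,5-trimethylcyclopent-2-en-1-one | CC1(C)C=CC(=O)[C@@]1(C)[C@]1(O)CC[C@@]2(C)[C@H](Br)CC[C@](C)(O)[C@]2(O)C1 | intermediate
22 | (2R,4S)-4-bromo-2-[(2S,4aR,5R,8S,8aS)-5-bromo-2,8,8a-trihydroxy-4a,8-dimethyldecahydronaphthalen-2-yl]-2,3,3-trimethylcyclopentan-1-one | CC1(C)[C@@H](Br)CC(=O)[C@@]1(C)[C@]1(O)CC[C@@]2(C)[C@H](Br)CC[C@](C)(O)[C@]2(O)C1 | intermediate
23 | (1R,4S,4aS,6S,8aR)-1-bromo-6-[(1S,2R,4S)-4-bromo-2-hydroxy-1,5,5-trimethylcyclopentyl]-4,8a-dimethyldecahydronaphthalene-4,4a,6-triol (CNP0390567.2) | CC1(C)[C@@H](Br)C[C@@H](O)[C@@]1(C)[C@]1(O)CC[C@@]2(C)[C@H](Br)CC[C@](C)(O)[C@]2(O)C1 | target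

## Step count and risk

Total steps: 12 (three of them two-stage, one-flask operations). Longest linear sequence: 11 (steps 1–6 and 8–12; step 7 is the side branch).

Three steps most likely to fail:

**Step 9 (the new ring expansion).** The C-1′ selectivity may be low, the cyclobutylcarbinyl radical may ring-open before cobalt capture, or a hydroxyl may trap the cation. The fallback uses known chemistry and sets out from 17. N-Iodosuccinimide (CH2Cl2, −40 °C) triggers the established iodonium-induced semipinacol ring expansion and gives the iodomethyl ketone F1, whose C-1′ epimers are separated. Hydrogenolysis of the primary C–I bond (H2, Pd/C, Et3N, EtOAc) then gives 18, where the route is rejoined. Hydrogenolysis is chosen over a tin hydride because the β-keto primary radical could undergo Dowd–Beckwith ring enlargement.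

**Step 12 (HBr addition and reduction).** The tertiary carbinols may ionise in HBr, or the C-4′ equilibrium may be unfavourable. The fallback sets out from 21 and relies on kinetic face control followed by inversion. Nucleophilic epoxidation (H2O2, K2CO3, MeOH, 0 °C, brief, to limit retro-aldol cleavage) on the face opposite the decalinyl group gives the epoxy ketone F2. SmI2 (THF/MeOH, −90 °C) cleaves the α C–O bond to give the β-hydroxy ketone F3, with the 4′-hydroxyl trans to the decalinyl group. Appel bromination (PPh3, CBr4, CH2Cl2) with inversion gives 22, which is reduced with NaBH4 as in step 12.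

**Step 8 (fragment coupling).** Ketone 10 may enolise, or the C-6 face selectivity may be poor. The fallback sets out from 10 and reverses the order of the two carbonyl additions. (1-Bromoethenyl)lithium 13 (made as in step 7, −110 °C), which adds to enolisable ketones without proton transfer, converts 10 into the bromoallylic alcohol F4, whose C-6 epimers are separated. n-BuLi (1 equiv) then t-BuLi (2 equiv) at −100 °C, where the vinyl C–Br bond exchanges much faster than the neopentylic secondary C–Br bond, followed by 2,2-dimethylcyclobutan-1-one 11, gives 17, where the route is rejoined.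

Further compounds
F1 | step 9 | (2S)-2-[(2S,4aR,5R)-5-bromo-2-hydroxy-4a,8-dimethyl-1,2,3,4,4a,5,6,7-octahydronaphthalen-2-yl]-2-(iodomethyl)-3,3-dimethylcyclopentan-1-one | CC1(C)CCC(=O)[C@@]1(CI)[C@]1(O)CC[C@@]2(C)[C@H](Br)CCC(C)=C2C1
F2 | step 12 | 2,3-epoxide of enone 21, oxirane oxygen trans to the decalinyl group (on the face of the C-1′ methyl) | CC1(C)[C@@H]2O[C@@H]2C(=O)[C@@]1(C)[C@]1(O)CC[C@@]2(C)[C@H](Br)CC[C@](C)(O)[C@]2(O)C1
F3 | step 12 | (2R,4R)-2-[(2S,4aR,5R,8S,8aS)-5-bromo-2,8,8a-trihydroxy-4a,8-dimethyldecahydronaphthalen-2-yl]-4-hydroxy-2,3,3-trimethylcyclopentan-1-one | CC1(C)[C@H](O)CC(=O)[C@@]1(C)[C@]1(O)CC[C@@]2(C)[C@H](Br)CC[C@](C)(O)[C@]2(O)C1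
F4 | step 8 | (2S,4aR,5R)-5-bromo-2-(1-bromoethenyl)-4a,8-dimethyl-1,2,3,4,4a,5,6,7-octahydronaphthalen-2-ol | C=C(Br)[C@]1(O)CC[C@@]2(C)[C@H](Br)CCC(C)=C2C1
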